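**Plan**

- Retrosynthetic cuts: first C7'–C1' (ring B aryl to the carbinol carbon), then C4–C7' and C3–C7 together on the lactone, and C7''–C8'' inside the ring B/ring C side fragment; the C8''–O–C4' aryl ether comes in with 4-bromo-2-methoxyphenol.
- Enabling feature: in the γ-lactone O1–C2(=O)–C3–C4–C5 the trans pair C3/C4 carries the ring A benzylic carbon C7 on C3 and the ring B carbinol carbon C7' on C4. These are the α and β carbons of a butenolide, so a C7' acyl-anion equivalent and a ring A benzyl halide can be added across C3=C4 in one flask.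
- Forward order: the lactone ring is carried in from furfural as the (5R)-menthyloxybutenolide; step 6 joins thioacetal carbon, butenolide and ring A bromide (no ring closes); the C5 acetal becomes CH2–O, the thioacetal becomes the aldehyde, and the ring B aryltitanium bearing the protected glycerol and ring C adds; desilylation and hydrogenolysis finish.
- Stereochemistry: C4 from the C5 menthyloxy acetal (anti addition), C3 from C4 (trans alkylation), C7' from C4 by Felkin–Anh addition, C7''/C8'' from an Evans syn aldol with (R)-4-benzyloxazolidin-2-one (syn = threo, 7''S,8''S).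

Key step: step 6

Remark on the chemistry: C7''/C8''/C9'' are the glycerol carbons on ring C, and the addition to aldehyde 26 is assumed to take the C3 ring branch as the large Felkin–Anh substituent, which leads to 7'R.

**Route**

Step 1
Reactants: 1 furfural
Product: 2 5-hydroxyfuran-2(5H)-one (racemic)
Conditions: O2, hν (visible lamp), methylene blue [3,7-bis(dimethylamino)phenothiazin-5-ium chloride] (cat.), MeOH, rt
Reagents that add atoms: dioxygen, O=O
Why: Sensitised singlet-oxygen [4+2] cycloaddition to the furan gives an endoperoxide that methanol opens with loss of the formyl carbon as methyl formate, the standard photooxygenation route to the racemic γ-hydroxybutenolide.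

Step 2
Reactants: 2 5-hydroxyfuran-2(5H)-one; 3 (1R,2S,5R)-menthol
Product: 5 (5R)-5-[(1R,2S,5R)-menthyloxy]furan-2(5H)-one, via 5S acetal epimer 4 (not isolated)
Conditions: p-toluenesulfonic acid (cat.), toluene, reflux, Dean–Stark; crystallise from hexane, −20 °C; mother liquor re-equilibrated with the same acid and recrystallised
Reagents that add atoms: none
Why: Acid-catalysed acetal exchange gives both C5 epimers, which interconvert through the oxocarbenium ion under the same acid, so that crystallisation of the less soluble 5R epimer and re-equilibration of the mother liquor (crystallisation-induced epimerisation) should funnel the material into 5, whose C5 configuration is thus set by the menthol auxiliary.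

Step 3
Reactants: 6 vanillin
Product: 7 4-(benzyloxy)-3-methoxybenzaldehyde
Conditions: BnBr, K2CO3, DMF, rt
Reagents that add atoms: benzyl bromide, BrCc1ccccc1
Why: Williamson etherification of the acidic phenol proceeds cleanly under carbonate conditions and gives the aldehyde that serves both ring A (steps 4 to 6) and ring C (step 10).

Step 4
Reactants: 7 4-(benzyloxy)-3-methoxybenzaldehyde
Product: 8 [4-(benzyloxy)-3-methoxyphenyl]methanol
Conditions: NaBH4, MeOH, 0 °C
Reagents that add atoms: none
Why: Borohydride reduction of an aromatic aldehyde to the benzylic alcohol is routine and leaves the benzyl ether untouched.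

Step 5
Reactants: 8 [4-(benzyloxy)-3-methoxyphenyl]methanol
Product: 9 4-(benzyloxy)-3-methoxybenzyl bromide
Conditions: PBr3, Et2O, 0 °C
Reagents that add atoms: phosphorus tribromide, BrP(Br)Br
Why: Bromination of the electron-rich benzylic alcohol with PBr3 (SN2 displacement of the phosphite ester by bromide) is fast at 0 °C and the bromide is used freshly prepared because of its lability.

Step 6
Reactants: 10 bis(phenylthio)methane; 5 (5R)-5-[(1R,2S,5R)-menthyloxy]furan-2(5H)-one; 9 4-(benzyloxy)-3-methoxybenzyl bromide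
Product: 13 (3R,4R,5R)-3-[4-(benzyloxy)-3-methoxybenzyl]-4-[bis(phenylthio)methyl]-5-[(1R,2S,5R)-menthyloxy]dihydrofuran-2(3H)-one, via bis(phenylthio)methyllithium 11 (not isolated), via lithium lactone enolate 12 (not isolated)
Conditions: 10, n-BuLi, THF, −78 → 0 → −78 °C; 5, −78 °C; 9, DMPU, −78 → −30 °C; aq NH4Cl
Reagents that add atoms: none
Why: n-BuLi deprotonates 10 to the soft sulfur-stabilised carbanion 11, which adds in Michael fashion to C4 of butenolide 5 to give lithium enolate 12, and this enolate is C-alkylated at C3 by benzylic bromide 9 (SN2), so that C4–C7' and C3–C7 are forged in one flask. The closest known reaction type is the tandem conjugate addition/enolate alkylation of lithiated dithioacetals on 5-alkoxybutenolides that is used to assemble dibenzylbutyrolactone lignans. No ring is closed, since the lactone ring is already present in 5. C4 is controlled by the C5 acetal centre, whose menthyloxy group shields one face of the planar butenolide so that 11 enters anti to it, and C3 is controlled by C4, whose bulky bis(phenylthio)methyl group sends the bromide to the opposite face of the planar enolate, which should give the 3,4-trans,4,5-trans lactone. The step needs 1,4- over 1,2-addition, secured by the delocalised thioacetal anion and the poorly electrophilic lactone carbonyl, and clean C-monoalkylation, secured by the reactive benzylic bromide, DMPU as cosolvent and low temperature.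

Step 7
Reactants: 13 the 3-benzyl-4-[bis(phenylthio)methyl]-5-menthyloxy lactone
Product: 16 (3R,4R)-3-[4-(benzyloxy)-3-methoxybenzyl]-4-[bis(phenylthio)methyl]dihydrofuran-2(3H)-one, via aldehyde carboxylate 14 (not isolated), via hydroxy carboxylate 15 (not isolated)
Conditions: KOH, NaBH4, EtOH–H2O, 0 °C → rt; then 2 M HCl to pH 2, rt
Reagents that add atoms: potassium hydroxide, [K+].[OH-] (its oxygen enters the carboxylate and is retained statistically on relactonisation)
Why: Saponification of the acylal-type lactone expels menthol and unveils the C5 aldehyde, which NaBH4 present from the outset reduces before C4 can epimerise, and acidification relactonises the 4-hydroxy acid (hydrolysis, reduction and lactonisation in one pot), so the former auxiliary carbon becomes the lactone CH2–O while C3 and C4 are retained.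

Step 8
Reactants: 17 4-bromo-2-methoxyphenol
Product: 18 2-(4-bromo-2-methoxyphenoxy)acetic acid
Conditions: ClCH2CO2H, NaOH, H2O, reflux; then HCl
Reagents that add atoms: chloroacetic acid, OC(=O)CCl
Why: Williamson etherification of the sodium phenoxide with chloroacetate is the classical aryloxyacetic acid synthesis and does not touch the aryl bromide.

Step 9
Reactants: 18 2-(4-bromo-2-methoxyphenoxy)acetic acid; 19 (R)-4-benzyloxazolidin-2-one
Product: 21 (R)-4-benzyl-3-[2-(4-bromo-2-methoxyphenoxy)acetyl]oxazolidin-2-one, via mixed pivalic anhydride 20 (not isolated)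
Conditions: t-BuCOCl, Et3N, THF, −20 °C; then 19, LiCl, −20 °C → rt
Reagents that add atoms: none
Why: Activation as the mixed pivalic anhydride followed by LiCl/Et3N-mediated N-acylation of the oxazolidinone is a standard way to Evans imides and acylation occurs at the less hindered aryloxyacetyl carbonyl.

Step 10
Reactants: 21 (R)-4-benzyl-3-[2-(4-bromo-2-methoxyphenoxy)acetyl]oxazolidin-2-one; 7 4-(benzyloxy)-3-methoxybenzaldehyde
Product: 23 (R)-4-benzyl-3-[(2R,3S)-3-[4-(benzyloxy)-3-methoxyphenyl]-2-(4-bromo-2-methoxyphenoxy)-3-hydroxypropanoyl]oxazolidin-2-one, via Z boron enolate 22 (not isolated)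
Conditions: Bu2BOTf, i-Pr2NEt, CH2Cl2, −78 → 0 °C; 7, −78 → 0 °C; pH 7 buffer, MeOH, 30% H2O2, 0 °C
Reagents that add atoms: none
Why: Evans syn aldol reaction: the chelation-free Z-dibutylboron enolate reacts through a Zimmerman–Traxler chair on the face away from the auxiliary benzyl group, which should set C8'' and C7'' as the 2R,3S syn (threo) pair that corresponds to 7''S,8''S in the target.

Step 11
Reactants: 23 the syn aldol imide
Product: 24 (1S,2S)-1-[4-(benzyloxy)-3-methoxyphenyl]-2-(4-bromo-2-methoxyphenoxy)propane-1,3-diol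
Conditions: LiBH4, THF, MeOH (1 equiv), 0 °C
Reagents that add atoms: none
Why: Reductive cleavage of the imide with LiBH4 at 0 °C delivers the primary alcohol and returns the auxiliary without retro-aldol epimerisation, the usual way to unload Evans aldol adducts as 1,3-diols.

Step 12
Reactants: 24 the threo 1,3-diol
Product: 25 (4S,5S)-4-[4-(benzyloxy)-3-methoxyphenyl]-5-(4-bromo-2-methoxyphenoxy)-2,2-di-tert-butyl-1,3,2-dioxasilinane
Conditions: t-Bu2Si(OTf)2, 2,6-lutidine, CH2Cl2, 0 °C → rt
Reagents that add atoms: di-tert-butylsilyl bis(trifluoromethanesulfonate), CC(C)(C)[Si](OS(=O)(=O)C(F)(F)F)(OS(=O)(=O)C(F)(F)F)C(C)(C)C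
Why: Cyclic di-tert-butylsilylene protection of the 1,3-diol masks both hydroxyls in one operation with a group that tolerates aryllithium formation and is later removed by fluoride under nearly neutral conditions.

Step 13
Reactants: 16 the 4-[bis(phenylthio)methyl] lactone
Product: 26 (3R,4R)-4-[4-(benzyloxy)-3-methoxybenzyl]-5-oxotetrahydrofuran-3-carbaldehyde
Conditions: HgO, BF3·OEt2, THF–H2O, 0 °C → rt; filter, use at once (25 already in hand)
Reagents that add atoms: water, O
Why: Thiophilic mercury-assisted hydrolysis of the S,S-acetal liberates the aldehyde under non-basic conditions that spare the lactone and benzyl ether, and any enolisation at C4 would relax towards the favoured 3,4-trans lactone, the aldehyde being carried on without storage.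

Step 14
Reactants: 25 the silylene-protected aryl bromide; 26 the lactone aldehyde
Product: 29 (3R,4R)-3-[4-(benzyloxy)-3-methoxybenzyl]-4-[(R)-hydroxy(aryl)methyl]dihydrofuran-2(3H)-one in which aryl is 3-methoxy-4-{[(4S,5S)-4-(4-benzyloxy-3-methoxyphenyl)-2,2-di-tert-butyl-1,3,2-dioxasilinan-5-yl]oxy}phenyl, via aryllithium 27 (not isolated), via aryltitanium triisopropoxide 28 (not isolated)
Conditions: 25 (1.3 equiv), n-BuLi, THF, −78 °C; ClTi(OiPr)3, −78 → −40 °C; 26, −78 → 0 °C; aq NH4Cl
Reagents that add atoms: none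
Why: Bromine–lithium exchange and transmetalation to the weakly basic aryltitanium triisopropoxide allow chemoselective 1,2-addition to the aldehyde in the presence of the lactone without enolising C4, and Felkin–Anh control from C4 (aryl entering anti to the C3 ring branch with the C5 methylene inside) should set C7' as R.

Step 15
Reactants: 29 the silylene-protected carbinol
Product: 30 (3R,4R)-3-[4-(benzyloxy)-3-methoxybenzyl]-4-[(R)-hydroxy(4-{[(1S,2S)-1-(4-benzyloxy-3-methoxyphenyl)-1,3-dihydroxypropan-2-yl]oxy}-3-methoxyphenyl)methyl]dihydrofuran-2(3H)-one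
Conditions: HF·pyridine, pyridine, THF, 0 °C → rt
Reagents that add atoms: none
Why: Fluoride-mediated cleavage of the silylene (Si–F bond formation) under pyridine-buffered conditions frees the C7'' and C9'' hydroxyls without base-induced translactonisation or acid-induced ionisation of the benzylic alcohols, and is done before debenzylation so that no para-hydroxybenzylic silyl ether is exposed to fluoride.

Step 16
Reactants: 30 the bis(benzyl ether) triol
Product: 31 target, (3R,4R)-3-(4-hydroxy-3-methoxybenzyl)-4-[(R)-hydroxy(4-{[(1S,2S)-1,3-dihydroxy-1-(4-hydroxy-3-methoxyphenyl)propan-2-yl]oxy}-3-methoxyphenyl)methyl]dihydrofuran-2(3H)-one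
Conditions: H2 (1 atm), 10% Pd/C, EtOAc–EtOH, rt, stopped after uptake of 2 equiv H2
Reagents that add atoms: none
Why: Neutral Pd-catalysed hydrogenolysis cleaves the two aryl benzyl ethers, which react much faster than the two secondary benzylic alcohols, so stopping at two equivalents of H2 should deliver the target with all five stereocentres intact.

**Compound list**

1 | furfural | O=Cc1ccco1 | starting material
2 | 5-hydroxyfuran-2(5H)-one (racemic) | O=C1OC(O)C=C1 | intermediate
3 | (1R,2S,5R)-menthol | O[C@@H]1C[C@H](C)CC[C@H]1C(C)C | starting material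
4 | (5S)-5-[(1R,2S,5R)-menthyloxy]furan-2(5H)-one | O=C1O[C@H](O[C@@H]2C[C@H](C)CC[C@H]2C(C)C)C=C1 | intermediate
5 | (5R)-5-[(1R,2S,5R)-menthyloxy]furan-2(5H)-one | O=C1O[C@@H](O[C@@H]2C[C@H](C)CC[C@H]2C(C)C)C=C1 | intermediate
6 | vanillin | COc1cc(C=O)ccc1O | starting material
7 | 4-(benzyloxy)-3-methoxybenzaldehyde | COc1cc(C=O)ccc1OCc1ccccc1 | intermediate
8 | [4-(benzyloxy)-3-methoxyphenyl]methanol | COc1cc(CO)ccc1OCc1ccccc1 | intermediate
9 | 4-(benzyloxy)-3-methoxybenzyl bromide | COc1cc(CBr)ccc1OCc1ccccc1 | intermediate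
10 | bis(phenylthio)methane | C(Sc1ccccc1)Sc1ccccc1 | starting material
11 | bis(phenylthio)methyllithium | [Li]C(Sc1ccccc1)Sc1ccccc1 | intermediate
12 | lithium enolate of (4R,5R)-4-[bis(phenylthio)methyl]-5-[(1R,2S,5R)-menthyloxy]dihydrofuran-2(3H)-one | [Li]OC1=C[C@@H](C(Sc2ccccc2)Sc2ccccc2)[C@H](O[C@@H]2C[C@H](C)CC[C@H]2C(C)C)O1 | intermediate
13 | (3R,4R,5R)-3-[4-(benzyloxy)-3-methoxybenzyl]-4-[bis(phenylthio)methyl]-5-[(1R,2S,5R)-menthyloxy]dihydrofuran-2(3H)-one | COc1cc(C[C@H]2C(=O)O[C@@H](O[C@@H]3C[C@H](C)CC[C@H]3C(C)C)[C@@H]2C(Sc4ccccc4)Sc4ccccc4)ccc1OCc1ccccc1 | intermediate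
14 | potassium (2R,3R)-2-[4-(benzyloxy)-3-methoxybenzyl]-3-formyl-4,4-bis(phenylthio)butanoate | [K+].[O-]C(=O)[C@H](Cc1ccc(OCc2ccccc2)c(OC)c1)[C@H](C=O)C(Sc1ccccc1)Sc1ccccc1 | intermediate
15 | potassium (2R,3R)-2-[4-(benzyloxy)-3-methoxybenzyl]-3-(hydroxymethyl)-4,4-bis(phenylthio)butanoate | [K+].[O-]C(=O)[C@H](Cc1ccc(OCc2ccccc2)c(OC)c1)[C@H](CO)C(Sc1ccccc1)Sc1ccccc1 | intermediate
16 | (3R,4R)-3-[4-(benzyloxy)-3-methoxybenzyl]-4-[bis(phenylthio)methyl]dihydrofuran-2(3H)-one | COc1cc(C[C@H]2C(=O)OC[C@@H]2C(Sc3ccccc3)Sc3ccccc3)ccc1OCc1ccccc1 | intermediate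
17 | 4-bromo-2-methoxyphenol | COc1cc(Br)ccc1O | starting material
18 | 2-(4-bromo-2-methoxyphenoxy)acetic acid | COc1cc(Br)ccc1OCC(=O)O | intermediate
19 | (R)-4-benzyloxazolidin-2-one | O=C1N[C@H](Cc2ccccc2)CO1 | starting material
20 | 2-(4-bromo-2-methoxyphenoxy)acetic pivalic anhydride | COc1cc(Br)ccc1OCC(=O)OC(=O)C(C)(C)C | intermediate
21 | (R)-4-benzyl-3-[2-(4-bromo-2-methoxyphenoxy)acetyl]oxazolidin-2-one | COc1cc(Br)ccc1OCC(=O)N1[C@H](Cc2ccccc2)COC1=O | intermediate
22 | Z-dibutylboron enolate of 21 | COc1cc(Br)ccc1O/C=C(\OB(CCCC)CCCC)N1[C@H](Cc2ccccc2)COC1=O | intermediate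
23 | (R)-4-benzyl-3-[(2R,3S)-3-[4-(benzyloxy)-3-methoxyphenyl]-2-(4-bromo-2-methoxyphenoxy)-3-hydroxypropanoyl]oxazolidin-2-one | COc1cc(Br)ccc1O[C@@H](C(=O)N1[C@H](Cc2ccccc2)COC1=O)[C@@H](O)c1ccc(OCc2ccccc2)c(OC)c1 | intermediate
24 | (1S,2S)-1-[4-(benzyloxy)-3-methoxyphenyl]-2-(4-bromo-2-methoxyphenoxy)propane-1,3-diol | COc1cc(Br)ccc1O[C@@H](CO)[C@@H](O)c1ccc(OCc2ccccc2)c(OC)c1 | intermediate
25 | (4S,5S)-4-[4-(benzyloxy)-3-methoxyphenyl]-5-(4-bromo-2-methoxyphenoxy)-2,2-di-tert-butyl-1,3,2-dioxasilinane | COc1cc(Br)ccc1O[C@H]1CO[Si](C(C)(C)C)(C(C)(C)C)O[C@H]1c1ccc(OCc2ccccc2)c(OC)c1 | intermediate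
26 | (3R,4R)-4-[4-(benzyloxy)-3-methoxybenzyl]-5-oxotetrahydrofuran-3-carbaldehyde | COc1cc(C[C@H]2C(=O)OC[C@@H]2C=O)ccc1OCc1ccccc1 | intermediate
27 | aryllithium from 25 (Li in place of Br) | COc1cc([Li])ccc1O[C@H]1CO[Si](C(C)(C)C)(C(C)(C)C)O[C@H]1c1ccc(OCc2ccccc2)c(OC)c1 | intermediate
28 | aryltitanium triisopropoxide from 25 (Ti(OiPr)3 in place of Br) | COc1cc([Ti](OC(C)C)(OC(C)C)OC(C)C)ccc1O[C@H]1CO[Si](C(C)(C)C)(C(C)(C)C)O[C@H]1c1ccc(OCc2ccccc2)c(OC)c1 | intermediate
29 | (3R,4R)-3-[4-(benzyloxy)-3-methoxybenzyl]-4-[(R)-hydroxy(aryl)methyl]dihydrofuran-2(3H)-one, aryl = 3-methoxy-4-{[(4S,5S)-4-(4-benzyloxy-3-methoxyphenyl)-2,2-di-tert-butyl-1,3,2-dioxasilinan-5-yl]oxy}phenyl | COc1cc(C[C@H]2C(=O)OC[C@@H]2[C@@H](O)c2ccc(O[C@H]3CO[Si](C(C)(C)C)(C(C)(C)C)O[C@H]3c3ccc(OCc4ccccc4)c(OC)c3)c(OC)c2)ccc1OCc1ccccc1 | intermediate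
30 | (3R,4R)-3-[4-(benzyloxy)-3-methoxybenzyl]-4-[(R)-hydroxy(4-{[(1S,2S)-1-(4-benzyloxy-3-methoxyphenyl)-1,3-dihydroxypropan-2-yl]oxy}-3-methoxyphenyl)methyl]dihydrofuran-2(3H)-one | COc1cc(C[C@H]2C(=O)OC[C@@H]2[C@@H](O)c2ccc(O[C@@H](CO)[C@@H](O)c3ccc(OCc4ccccc4)c(OC)c3)c(OC)c2)ccc1OCc1ccccc1 | intermediate
31 | (3R,4R)-3-(4-hydroxy-3-methoxybenzyl)-4-[(R)-hydroxy(4-{[(1S,2S)-1,3-dihydroxy-1-(4-hydroxy-3-methoxyphenyl)propan-2-yl]oxy}-3-methoxyphenyl)methyl]dihydrofuran-2(3H)-one | COc1cc(C[C@H]2C(=O)OC[C@@H]2[C@@H](O)c2ccc(O[C@@H](CO)[C@@H](O)c3ccc(O)c(OC)c3)c(OC)c2)ccc1O | target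

**Step count and risks**

Total step count: 16. Longest linear sequence: 9 steps (steps 3, 4, 5, 6, 7, 13, 14, 15, 16, from vanillin).

Steps most likely to fail:

1. Step 14. The Felkin–Anh preference exerted by a ring stereocentre may give poor facial selectivity at C7', and the sluggish aryltitanium may leave time for the titanium alkoxide to translactonise on warming. The fallback sets out from 29 obtained as a C7' epimer mixture. Oxidation with Dess–Martin periodinane (CH2Cl2, NaHCO3, 0 °C) should give the aryl ketone F1. Reagent-controlled Corey–Bakshi–Shibata reduction with stoichiometric 2-methyl-CBS-oxazaborolidine (the enantiomer that favours the required epimer) and catecholborane in toluene at −78 °C, with the aryl group as the large substituent, is expected to deliver hydride to the face that gives 7'R. It has to override the substrate's own hydride preference for the 7'S epimer. The sequence comes back to the route at 29.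

2. Step 13. Mercury-assisted hydrolysis of the diaryl thioacetal may be slow, and during it the β-acyloxy aldehyde can enolise (loss of C4 integrity) or undergo β-elimination with opening of the lactone. The fallback sets out from 16. Oxidative acetal exchange with PhI(OCOCF3)2 in MeOH at rt should give the dimethyl acetal F2, which can be purified and stored. Brief treatment with aqueous oxalic acid on silica gel in CH2Cl2, immediately before step 14, should release the aldehyde without metal salts, and the sequence comes back at 26.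

3. Step 6. Trapping of enolate 12 may be incomplete or unselective, through proton transfer from the acidic thioacetal CH, O-alkylation, or retro-Michael loss of the thioacetal on warming. The fallback sets out from 5 and 10. The conjugate addition is run alone and quenched with NH4Cl at −78 °C to isolate the conjugate adduct F3. Enolate 12 is then regenerated with LiN(SiMe3)2 in THF–DMPU at −78 °C and alkylated with 9 trans to the C4 substituent, and the sequence comes back at 13.

**Further compounds**

F1 | step 14 | (3R,4R)-3-[4-(benzyloxy)-3-methoxybenzyl]-4-(aroyl)dihydrofuran-2(3H)-one, aroyl = 3-methoxy-4-{[(4S,5S)-4-(4-benzyloxy-3-methoxyphenyl)-2,2-di-tert-butyl-1,3,2-dioxasilinan-5-yl]oxy}benzoyl | COc1cc(C[C@H]2C(=O)OC[C@@H]2C(=O)c2ccc(O[C@H]3CO[Si](C(C)(C)C)(C(C)(C)C)O[C@H]3c3ccc(OCc4ccccc4)c(OC)c3)c(OC)c2)ccc1OCc1ccccc1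
F2 | step 13 | (3R,4R)-3-[4-(benzyloxy)-3-methoxybenzyl]-4-(dimethoxymethyl)dihydrofuran-2(3H)-one | COc1cc(C[C@H]2C(=O)OC[C@@H]2C(OC)OC)ccc1OCc1ccccc1
F3 | step 6 | (4R,5R)-4-[bis(phenylthio)methyl]-5-[(1R,2S,5R)-menthyloxy]dihydrofuran-2(3H)-one | O=C1C[C@@H](C(Sc2ccccc2)Sc2ccccc2)[C@H](O[C@@H]2C[C@H](C)CC[C@H]2C(C)C)O1
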